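**Retrosynthetic overview**
1. Target 27 ⇒ C1 alcohol 25 + 13-methyltetradecanoic acid 3 (esterification at C1; the triol is unmasked last from an acetonide and a TES ether). Acid 3 ⇐ 11-bromoundecanoic acid + isobutylmagnesium bromide.
2. C1 carbinol ⇐ CBS reduction of aryl ketone 24. Key C2–C3 bond ⇐ Mukaiyama aldol of the enol silane of methyl ketone 17 with aldehyde 21 (Felkin control sets C3; C4 and C5 come from L-tartaric acid via threitol acetonide 18).
3. Ketone 17 ⇐ Weinreb amide 15 ⇐ bis-oxazole ester 14.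
4. Ring order: ring B (5-substituted oxazole) first, by van Leusen reaction of 3-(benzyloxy)propanal with TosMIC. Ring A (2,4-disubstituted oxazole) second, by cyclodehydration of a serine amide to the oxazoline and then oxidation. The dioxolane is a chiral-pool protecting ring removed at the end.

Assumption: the SMILES is read as (1R,3S,4R,5S)-3,4,5-trihydroxy-1-[2-(1,3-oxazol-5-ylmethyl)-1,3-oxazol-4-yl]hexyl 13-methyltetradecanoate (1,3-syn, 3,4-anti, 4,5-syn).

**Route**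

Step 1
Reactants: 1 11-bromoundecanoic acid; 2 isobutylmagnesium bromide
Product: 3 13-methyltetradecanoic acid
Conditions: 2 (3 equiv), Li2CuCl4 (3 mol%), THF, −20 °C → rt; then 1 M HCl
Reagents that add atoms: none
Why: Kochi-type Li2CuCl4-catalysed alkyl–alkyl cross-coupling of the primary bromide with the primary Grignard reagent, the first equivalent only forming the inert magnesium carboxylate.

Step 2
Reactants: 4 3-(benzyloxy)propan-1-ol
Product: 5 3-(benzyloxy)propanal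
Conditions: TEMPO (10 mol%), PhI(OAc)2 (1.1 equiv), CH2Cl2, rt
Reagents that add atoms: none
Why: TEMPO/oxoammonium oxidation of a primary alcohol stops at the aldehyde in the absence of water.

Step 3
Reactants: 5 3-(benzyloxy)propanal; 6 p-toluenesulfonylmethyl isocyanide (TosMIC)
Product: 8 5-[2-(benzyloxy)ethyl]-1,3-oxazole, via tosyloxazoline adduct 7 (not isolated)
Conditions: K2CO3 (2 equiv), MeOH, reflux
Reagents that add atoms: none
Why: van Leusen oxazole synthesis, in which addition–cyclisation of deprotonated TosMIC to the aldehyde and loss of sulfinate give ring B faster than β-elimination of the benzyloxy group.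

Step 4
Reactants: 8 5-[2-(benzyloxy)ethyl]-1,3-oxazole
Product: 9 2-(1,3-oxazol-5-yl)ethan-1-ol
Conditions: H2 (1 atm), Pd(OH)2/C, EtOH, rt
Reagents that add atoms: none
Why: Catalytic hydrogenolysis cleaves the benzyl ether while the aromatic oxazole is not reduced at 1 atm.

Step 5
Reactants: 9 2-(1,3-oxazol-5-yl)ethan-1-ol
Product: 10 (1,3-oxazol-5-yl)acetic acid
Conditions: TEMPO (20 mol%), PhI(OAc)2 (2.2 equiv), MeCN/H2O 1:1, rt
Reagents that add atoms: water, O
Why: TEMPO/PhI(OAc)2 oxidation in aqueous medium proceeds through the aldehyde hydrate to the acid under near-neutral conditions that the oxazole tolerates.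

Step 6
Reactants: 10 (1,3-oxazol-5-yl)acetic acid; 11 methyl L-serinate hydrochloride
Product: 12 methyl N-[(1,3-oxazol-5-yl)acetyl]-L-serinate
Conditions: EDC·HCl, HOBt, N-methylmorpholine, CH2Cl2, 0 °C → rt
Reagents that add atoms: none
Why: Carbodiimide/HOBt amide coupling, the amine being acylated far faster than the free serine hydroxyl.

Step 7
Reactants: 12 methyl N-[(1,3-oxazol-5-yl)acetyl]-L-serinate
Product: 13 methyl (4S)-2-(1,3-oxazol-5-ylmethyl)-4,5-dihydro-1,3-oxazole-4-carboxylate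
Conditions: Deoxo-Fluor [(MeOCH2CH2)2NSF3] (1.1 equiv), CH2Cl2, −20 °C; aq. NaHCO3 quench; short silica plug
Reagents that add atoms: none
Why: Wipf–Williams cyclodehydration of the β-hydroxy amide, in which the activated primary hydroxyl is displaced by the amide oxygen to close the oxazoline without touching the serine α-carbon.

Step 8
Reactants: 13 methyl (4S)-2-(1,3-oxazol-5-ylmethyl)-4,5-dihydro-1,3-oxazole-4-carboxylate
Product: 14 methyl 2-(1,3-oxazol-5-ylmethyl)-1,3-oxazole-4-carboxylate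
Conditions: BrCCl3 (3 equiv), DBU (3 equiv), CH2Cl2, 0 °C → rt
Reagents that add atoms: none
Why: Williams BrCCl3/DBU oxidation, in which bromination–dehydrobromination at the ester-activated C4 aromatises the oxazoline to ring A (the serine stereocentre is deliberately destroyed).

Step 9
Reactants: 14 methyl 2-(1,3-oxazol-5-ylmethyl)-1,3-oxazole-4-carboxylate
Product: 15 N-methoxy-N-methyl-2-(1,3-oxazol-5-ylmethyl)-1,3-oxazole-4-carboxamide
Conditions: MeNHOMe·HCl (3 equiv), Me3Al (3 equiv), CH2Cl2, 0 °C → rt; cold 1 M HCl work-up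
Reagents that add atoms: N,O-dimethylhydroxylamine hydrochloride, CNOC.Cl
Why: Weinreb aminolysis of the ester by the aluminium amide avoids a basic saponification step.

Step 10
Reactants: 15 N-methoxy-N-methyl-2-(1,3-oxazol-5-ylmethyl)-1,3-oxazole-4-carboxamide; 16 methylmagnesium bromide
Product: 17 1-[2-(1,3-oxazol-5-ylmethyl)-1,3-oxazol-4-yl]ethan-1-one
Conditions: 16 (1.5 equiv), THF, −78 → 0 °C; aq. NH4Cl
Reagents that add atoms: none
Why: Weinreb ketone synthesis, the stable magnesium chelate preventing over-addition, with low temperature keeping the oxazole C2–H untouched.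

Step 11
Reactants: 18 [(4S,5S)-2,2-dimethyl-1,3-dioxolane-4,5-diyl]dimethanol (2,3-O-isopropylidene-L-threitol)
Product: 19 [(4S,5S)-5-(hydroxymethyl)-2,2-dimethyl-1,3-dioxolan-4-yl]methyl 4-methylbenzenesulfonate
Conditions: TsCl (1.05 equiv), Ag2O (1.5 equiv), KI (0.2 equiv), CH2Cl2, rt
Reagents that add atoms: p-toluenesulfonyl chloride, Cc1ccc(cc1)S(=O)(=O)Cl
Why: Ag2O-mediated monosulfonylation of a C2-symmetric diol, where both hydroxyls are equivalent and bis-tosylation is suppressed.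

Step 12
Reactants: 19 [(4S,5S)-5-(hydroxymethyl)-2,2-dimethyl-1,3-dioxolan-4-yl]methyl 4-methylbenzenesulfonate
Product: 20 [(4S,5S)-2,2,5-trimethyl-1,3-dioxolan-4-yl]methanol
Conditions: LiAlH4, THF, 0 °C → reflux; H2O/NaOH work-up
Reagents that add atoms: none
Why: SN2 hydride displacement of the primary tosylate creates the C6 methyl without touching a stereocentre, the trans-dioxolane preventing cyclisation of the free alkoxide.

Step 13
Reactants: 20 [(4S,5S)-2,2,5-trimethyl-1,3-dioxolan-4-yl]methanol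
Product: 21 (4R,5S)-2,2,5-trimethyl-1,3-dioxolane-4-carbaldehyde
Conditions: (COCl)2, DMSO, CH2Cl2, −78 °C; Et3N, → 0 °C; used crude
Reagents that add atoms: none
Why: Swern oxidation at low temperature gives the volatile α-alkoxy aldehyde without epimerisation (the trans isomer is also the stable one).

Step 14
Reactants: 17 1-[2-(1,3-oxazol-5-ylmethyl)-1,3-oxazol-4-yl]ethan-1-one
Product: 22 trimethyl({1-[2-(1,3-oxazol-5-ylmethyl)-1,3-oxazol-4-yl]ethenyl}oxy)silane
Conditions: TMSOTf (1.3 equiv), Et3N (2 equiv), CH2Cl2, 0 °C; used crude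
Reagents that add atoms: trimethylsilyl trifluoromethanesulfonate, C[Si](C)(C)OS(=O)(=O)C(F)(F)F
Why: Soft enolisation silylates only the methyl ketone and avoids strong bases that would metalate the oxazole C2–H or the CH2 between the rings.

Step 15
Reactants: 22 trimethyl({1-[2-(1,3-oxazol-5-ylmethyl)-1,3-oxazol-4-yl]ethenyl}oxy)silane; 21 (4R,5S)-2,2,5-trimethyl-1,3-dioxolane-4-carbaldehyde
Product: 23 (3S)-3-hydroxy-1-[2-(1,3-oxazol-5-ylmethyl)-1,3-oxazol-4-yl]-3-[(4S,5S)-2,2,5-trimethyl-1,3-dioxolan-4-yl]propan-1-one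
Conditions: BF3·OEt2 (2.5 equiv), CH2Cl2, −78 °C, 2 h; aq. NaHCO3
Reagents that add atoms: none
Why: Mukaiyama aldol addition through an open Felkin–Anh/Cornforth transition state, the enol silane attacking the BF3-activated aldehyde anti to the dioxolane C–O bond to set C3 as 3S (3,4-anti; the minor epimer is removed on silica).

Step 16
Reactants: 23 (3S)-3-hydroxy-1-[2-(1,3-oxazol-5-ylmethyl)-1,3-oxazol-4-yl]-3-[(4S,5S)-2,2,5-trimethyl-1,3-dioxolan-4-yl]propan-1-one
Product: 24 (3S)-1-[2-(1,3-oxazol-5-ylmethyl)-1,3-oxazol-4-yl]-3-[(triethylsilyl)oxy]-3-[(4R,5S)-2,2,5-trimethyl-1,3-dioxolan-4-yl]propan-1-one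
Conditions: TESOTf (1.3 equiv), 2,6-lutidine (2 equiv), CH2Cl2, −78 °C
Reagents that add atoms: triethylsilyl trifluoromethanesulfonate, CC[Si](CC)(CC)OS(=O)(=O)C(F)(F)F
Why: Silyl protection of the C3 hydroxyl under non-nucleophilic conditions avoids retro-aldol and leaves C1 as the only oxygen to be acylated later (the ring descriptor changes only through CIP priority).

Step 17
Reactants: 24 (3S)-1-[2-(1,3-oxazol-5-ylmethyl)-1,3-oxazol-4-yl]-3-[(triethylsilyl)oxy]-3-[(4R,5S)-2,2,5-trimethyl-1,3-dioxolan-4-yl]propan-1-one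
Product: 25 (1R,3S)-1-[2-(1,3-oxazol-5-ylmethyl)-1,3-oxazol-4-yl]-3-[(triethylsilyl)oxy]-3-[(4R,5S)-2,2,5-trimethyl-1,3-dioxolan-4-yl]propan-1-ol
Conditions: (S)-2-methyl-CBS-oxazaborolidine (0.3 equiv), BH3·SMe2 (1.5 equiv), THF, −20 °C; MeOH quench
Reagents that add atoms: none
Why: Corey–Bakshi–Shibata reduction, in which the (S)-oxazaborolidine binds the ketone with the oxazolyl group as the large substituent and delivers hydride to give the 1R carbinol (1,3-syn) under reagent control.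

Step 18
Reactants: 25 (1R,3S)-1-[2-(1,3-oxazol-5-ylmethyl)-1,3-oxazol-4-yl]-3-[(triethylsilyl)oxy]-3-[(4R,5S)-2,2,5-trimethyl-1,3-dioxolan-4-yl]propan-1-ol; 3 13-methyltetradecanoic acid
Product: 26 (1R,3S)-1-[2-(1,3-oxazol-5-ylmethyl)-1,3-oxazol-4-yl]-3-[(triethylsilyl)oxy]-3-[(4R,5S)-2,2,5-trimethyl-1,3-dioxolan-4-yl]propyl 13-methyltetradecanoate
Conditions: 3 (1.3 equiv), EDC·HCl (1.5 equiv), DMAP (0.5 equiv), CH2Cl2, 0 °C → rt
Reagents that add atoms: none
Why: Steglich esterification acylates the only free hydroxyl with retention at C1.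

Step 19
Reactants: 26 (1R,3S)-1-[2-(1,3-oxazol-5-ylmethyl)-1,3-oxazol-4-yl]-3-[(triethylsilyl)oxy]-3-[(4R,5S)-2,2,5-trimethyl-1,3-dioxolan-4-yl]propyl 13-methyltetradecanoate
Product: 27 (1R,3S,4R,5S)-3,4,5-trihydroxy-1-[2-(1,3-oxazol-5-ylmethyl)-1,3-oxazol-4-yl]hexyl 13-methyltetradecanoate
Conditions: TFA/H2O/THF (2:1:2), 0 °C → rt; evaporate with toluene, no basic wash
Reagents that add atoms: none
Why: Acid-catalysed hydrolysis removes the acetonide and the TES ether together, while the ester and both oxazoles are acid-stable and the base-free work-up avoids acyl migration.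

**Compound list**
1 | 11-bromoundecanoic acid | BrCCCCCCCCCCC(=O)O | starting material
2 | isobutylmagnesium bromide | CC(C)C[Mg]Br | starting material
3 | 13-methyltetradecanoic acid | CC(C)CCCCCCCCCCCC(=O)O | intermediate
4 | 3-(benzyloxy)propan-1-ol | OCCCOCc1ccccc1 | starting material
5 | 3-(benzyloxy)propanal | O=CCCOCc1ccccc1 | intermediate
6 | p-toluenesulfonylmethyl isocyanide (TosMIC) | Cc1ccc(cc1)S(=O)(=O)C[N+]#[C-] | starting material
7 | 5-[2-(benzyloxy)ethyl]-4-(4-methylbenzenesulfonyl)-4,5-dihydro-1,3-oxazole (racemic; both centres lost on elimination) | Cc1ccc(cc1)S(=O)(=O)C2N=COC2CCOCc3ccccc3 | intermediate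
8 | 5-[2-(benzyloxy)ethyl]-1,3-oxazole | c1ccccc1COCCc1cnco1 | intermediate
9 | 2-(1,3-oxazol-5-yl)ethan-1-ol | OCCc1cnco1 | intermediate
10 | (1,3-oxazol-5-yl)acetic acid | OC(=O)Cc1cnco1 | intermediate
11 | methyl L-serinate hydrochloride | Cl.COC(=O)[C@@H](N)CO | starting material
12 | methyl N-[(1,3-oxazol-5-yl)acetyl]-L-serinate | COC(=O)[C@H](CO)NC(=O)Cc1cnco1 | intermediate
13 | methyl (4S)-2-(1,3-oxazol-5-ylmethyl)-4,5-dihydro-1,3-oxazole-4-carboxylate | COC(=O)[C@@H]1COC(Cc2cnco2)=N1 | intermediate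
14 | methyl 2-(1,3-oxazol-5-ylmethyl)-1,3-oxazole-4-carboxylate | COC(=O)c1coc(Cc2cnco2)n1 | intermediate
15 | N-methoxy-N-methyl-2-(1,3-oxazol-5-ylmethyl)-1,3-oxazole-4-carboxamide | CON(C)C(=O)c1coc(Cc2cnco2)n1 | intermediate
16 | methylmagnesium bromide | C[Mg]Br | starting material
17 | 1-[2-(1,3-oxazol-5-ylmethyl)-1,3-oxazol-4-yl]ethan-1-one | CC(=O)c1coc(Cc2cnco2)n1 | intermediate
18 | [(4S,5S)-2,2-dimethyl-1,3-dioxolane-4,5-diyl]dimethanol | CC1(C)O[C@@H](CO)[C@H](CO)O1 | starting material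
19 | [(4S,5S)-5-(hydroxymethyl)-2,2-dimethyl-1,3-dioxolan-4-yl]methyl 4-methylbenzenesulfonate | CC1(C)O[C@@H](CO)[C@H](COS(=O)(=O)c2ccc(C)cc2)O1 | intermediate
20 | [(4S,5S)-2,2,5-trimethyl-1,3-dioxolan-4-yl]methanol | CC1(C)O[C@@H](CO)[C@H](C)O1 | intermediate
21 | (4R,5S)-2,2,5-trimethyl-1,3-dioxolane-4-carbaldehyde | CC1(C)O[C@@H](C=O)[C@H](C)O1 | intermediate
22 | trimethyl({1-[2-(1,3-oxazol-5-ylmethyl)-1,3-oxazol-4-yl]ethenyl}oxy)silane | C=C(O[Si](C)(C)C)c1coc(Cc2cnco2)n1 | intermediate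
23 | (3S)-3-hydroxy-1-[2-(1,3-oxazol-5-ylmethyl)-1,3-oxazol-4-yl]-3-[(4S,5S)-2,2,5-trimethyl-1,3-dioxolan-4-yl]propan-1-one | O=C(C[C@H](O)[C@@H]1OC(C)(C)O[C@H]1C)c1coc(Cc2cnco2)n1 | intermediate
24 | (3S)-1-[2-(1,3-oxazol-5-ylmethyl)-1,3-oxazol-4-yl]-3-[(triethylsilyl)oxy]-3-[(4R,5S)-2,2,5-trimethyl-1,3-dioxolan-4-yl]propan-1-one | O=C(C[C@H](O[Si](CC)(CC)CC)[C@@H]1OC(C)(C)O[C@H]1C)c1coc(Cc2cnco2)n1 | intermediate
25 | (1R,3S)-1-[2-(1,3-oxazol-5-ylmethyl)-1,3-oxazol-4-yl]-3-[(triethylsilyl)oxy]-3-[(4R,5S)-2,2,5-trimethyl-1,3-dioxolan-4-yl]propan-1-ol | O[C@H](C[C@H](O[Si](CC)(CC)CC)[C@@H]1OC(C)(C)O[C@H]1C)c1coc(Cc2cnco2)n1 | intermediate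
26 | (1R,3S)-1-[2-(1,3-oxazol-5-ylmethyl)-1,3-oxazol-4-yl]-3-[(triethylsilyl)oxy]-3-[(4R,5S)-2,2,5-trimethyl-1,3-dioxolan-4-yl]propyl 13-methyltetradecanoate | CC(C)CCCCCCCCCCCC(=O)O[C@H](C[C@H](O[Si](CC)(CC)CC)[C@@H]1OC(C)(C)O[C@H]1C)c1coc(Cc2cnco2)n1 | intermediate
27 | (1R,3S,4R,5S)-3,4,5-trihydroxy-1-[2-(1,3-oxazol-5-ylmethyl)-1,3-oxazol-4-yl]hexyl 13-methyltetradecanoate | CC(C)CCCCCCCCCCCC(=O)O[C@H](C[C@H](O)[C@H](O)[C@H](C)O)c1coc(Cc2cnco2)n1 | target

**Totals**
Total step count: 19. Longest linear sequence: 15 steps (steps 2–10, then 14–19, from 4 to 27).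

**Steps most likely to fail, with fallbacks**

Step 15, the aldol. The two oxazole nitrogens compete for BF3·OEt2, and the facial selectivity on aldehyde 21 may be only moderate. The fallback is a masked aldol by nitrile oxide cycloaddition; it sets out from ester 14 and aldehyde 21 and comes back at 23. Ester 14 is reduced with i-Bu2AlH (CH2Cl2, −78 °C) to 2-(1,3-oxazol-5-ylmethyl)-1,3-oxazole-4-carbaldehyde F1, which with NH2OH·HCl/NaOAc in EtOH gives (E)-N-hydroxy-1-[2-(1,3-oxazol-5-ylmethyl)-1,3-oxazol-4-yl]methanimine F2. Aldehyde 21 is methylenated (Ph3PCH3Br, KOtBu, THF, 0 °C) to (4S,5S)-4-ethenyl-2,2,5-trimethyl-1,3-dioxolane F3. Aqueous NaOCl in CH2Cl2 at 0 °C turns F2 into 2-(1,3-oxazol-5-ylmethyl)-1,3-oxazole-4-carbonitrile oxide F4, which is trapped in situ by F3 anti to the allylic C–O bond (inside-alkoxy transition state). This gives (5S)-3-[2-(1,3-oxazol-5-ylmethyl)-1,3-oxazol-4-yl]-5-[(4R,5S)-2,2,5-trimethyl-1,3-dioxolan-4-yl]-4,5-dihydro-1,2-oxazole F5. Mo(CO)6 in MeCN/H2O at 80 °C cleaves the N–O bond and hydrolyses the imine to 23.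

Step 17, the CBS reduction. Borane binding at the oxazole nitrogens and a possibly mismatched C3 stereocentre could erode the 1R selectivity. The fallback uses substrate-directed reduction and regioselective acylation without a silyl group; it sets out from 23 and comes back at target 27. Narasaka–Prasad reduction of 23 (Et2BOMe, NaBH4, THF/MeOH, −78 °C) gives the 1,3-syn diol (1R,3S)-1-[2-(1,3-oxazol-5-ylmethyl)-1,3-oxazol-4-yl]-3-[(4S,5S)-2,2,5-trimethyl-1,3-dioxolan-4-yl]propane-1,3-diol F6. Acylation with 1.0 equiv of acid 3 (DIC, catalytic DMAP, CH2Cl2, −20 °C) should favour the unhindered oxazolyl carbinol over the C3 hydroxyl flanked by the dioxolane; this regioselectivity is the weak point of the fallback. It gives (1R,3S)-3-hydroxy-1-[2-(1,3-oxazol-5-ylmethyl)-1,3-oxazol-4-yl]-3-[(4S,5S)-2,2,5-trimethyl-1,3-dioxolan-4-yl]propyl 13-methyltetradecanoate F7. TFA/H2O/THF then removes the acetonide to give 27.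

Step 8, the oxidation to ring A. The doubly activated CH2 between the two heterocycles may be brominated under BrCCl3/DBU. The fallback is a Hantzsch-type oxazole synthesis that builds the aromatic ring directly; it sets out from acid 10 and comes back at ester 14. Acid 10 is converted (NH4Cl, EDC·HCl, HOBt, i-Pr2NEt, DMF) into 2-(1,3-oxazol-5-yl)acetamide F8. F8 and methyl bromopyruvate (NaHCO3, THF, 60 °C) give methyl 4-hydroxy-2-(1,3-oxazol-5-ylmethyl)-4,5-dihydro-1,3-oxazole-4-carboxylate F9, which is dehydrated with (CF3CO)2O/pyridine at 0 °C to 14.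

**Further compounds**
F1 | step 15 | 2-(1,3-oxazol-5-ylmethyl)-1,3-oxazole-4-carbaldehyde | O=Cc1coc(Cc2cnco2)n1
F2 | step 15 | (E)-N-hydroxy-1-[2-(1,3-oxazol-5-ylmethyl)-1,3-oxazol-4-yl]methanimine | O/N=C/c1coc(Cc2cnco2)n1
F3 | step 15 | (4S,5S)-4-ethenyl-2,2,5-trimethyl-1,3-dioxolane | C=C[C@@H]1OC(C)(C)O[C@H]1C
F4 | step 15 | 2-(1,3-oxazol-5-ylmethyl)-1,3-oxazole-4-carbonitrile oxide | [O-][N+]#Cc1coc(Cc2cnco2)n1
F5 | step 15 | (5S)-3-[2-(1,3-oxazol-5-ylmethyl)-1,3-oxazol-4-yl]-5-[(4R,5S)-2,2,5-trimethyl-1,3-dioxolan-4-yl]-4,5-dihydro-1,2-oxazole | C[C@@H]1OC(C)(C)O[C@H]1[C@@H]2CC(=NO2)c3coc(Cc4cnco4)n3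
F6 | step 17 | (1R,3S)-1-[2-(1,3-oxazol-5-ylmethyl)-1,3-oxazol-4-yl]-3-[(4S,5S)-2,2,5-trimethyl-1,3-dioxolan-4-yl]propane-1,3-diol | O[C@H](C[C@H](O)[C@@H]1OC(C)(C)O[C@H]1C)c1coc(Cc2cnco2)n1
F7 | step 17 | (1R,3S)-3-hydroxy-1-[2-(1,3-oxazol-5-ylmethyl)-1,3-oxazol-4-yl]-3-[(4S,5S)-2,2,5-trimethyl-1,3-dioxolan-4-yl]propyl 13-methyltetradecanoate | CC(C)CCCCCCCCCCCC(=O)O[C@H](C[C@H](O)[C@@H]1OC(C)(C)O[C@H]1C)c1coc(Cc2cnco2)n1
F8 | step 8 | 2-(1,3-oxazol-5-yl)acetamide | NC(=O)Cc1cnco1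
F9 | step 8 | methyl 4-hydroxy-2-(1,3-oxazol-5-ylmethyl)-4,5-dihydro-1,3-oxazole-4-carboxylate (racemic) | COC(=O)C1(O)COC(Cc2cnco2)=N1
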